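**The leftover.** At 6.00 d the beta run shows Z at 24% and E at 0%, so 76.0% of the X charged stands in neither column.

| flask | X | Q | remark | time |
|---|---|---|---|---|
| theta | 20 mM | 30 mM | the very flask that is asked about, followed so far |  |
| beta | 20 mM | 20 mM | run made earlier |  |
| flask | 20 mM | 30.0 mM |  | 15 d |

- theta (time / h: Z / %, E / %): 3.00: 0, 9; 6.00: 4, 17; 12.0: 11, 29; 25.0: 16, 25; 40.0: 20, 17
- beta (time / d: Z / %, E / %): 0.500: 8, 26; 1.67: 19, 18; 3.00: 23, 7; 4.00: 27, 2; 6.00: 24, 0

(scatter of a reading: 1.5 percentage points)



1. share of Z in Z plus E at 3.0 h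
2. share of Z in Z plus E at 30 h
3. share of Z in Z plus E at 15 d

**The ledger.** X is booked as the limiting reagent on a supposition the readings cannot test: that Q is used one for one, which leaves the flask 10.0 mM of Q over. X is also booked as spent by the last beta readings. The first entry is Z, read as the mean of 27% at 4.00 d and 24% at 6.00 d. This gives φ = 25.5%, the Z tally, meaning Z standing per X spent once E has faded. The second entry is E, read at 2% and then 0% at those times. The third entry is the unseen remainder, 74.5%, and with it the books close.

**The transfer.** At 40.0 h the flask's own run reads Z 20% and E 17%, and beta reads 19% and 18% at 1.67 d, within the scatter of 1.5 percentage points. Earlier the two runs part: at 12.0 h the flask's own run reads Z 11% and E 29%, against 8% and 26% for beta at 0.500 d, both up by 3 points, so the extra Q may speed the early run. But φ counts Z per X spent and says nothing of pace, so it is carried to the flask as a supposition. Booking E generously at its beta reading of 2%, this reckoning puts the share of Z in Z plus E at 15 d at 92.7% or higher.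

**The forecast.** The forecast gives 9% at 3.0 h, 44% at 30 h and, above this floor, 97% at 15 d, on the ground that “Z should therefore dominate, with a small allowance for residual E”.

**The result.** The flask gives 17.9%, 46.5% and 99.1% at those times.

    X + Q → J + D (k = 7.70 M⁻¹ h⁻¹)
    J ⇌ Z (K = 76.0, k = 0.0260 h⁻¹)
    E + D → L (k = 5.10 M⁻¹ h⁻¹)
    J ⇌ E (K = 2.90, k = 0.130 h⁻¹)

**What ran.** In the flask, X + Q → J + D ran while X lasted, and by 1.50 d X was down to 2.18% with 9.62 mM of D standing. E + D → L ran on, so that at 15.0 d X stood at 0%, Q at 33% of its own charge, L at 74.5% and Z at 25.2%, against φ of 25.5%. In the neighbour charged with 34 mM of X, Q stands at 0% and X at 11.8% at 15.0 d, so φ on the X spent gives 22.5%, and Z stands at 20.2%.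

All runs were computed for an exercise; noise was put on by code.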